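Readings and results were computed on assumed constants, noise included.

The closed, stirred flask is taken here to draw its nucleophile from a gas held at 200 mM, and each electrophile that reacts is taken to set one acid free.

in all of them: gas 200 mM (held)

| charge | electrophile | free base | scavenger | remark | time |
|---|---|---|---|---|---|
| dawn | 0.50 M | 1 M | 0.80 M | run made earlier |  |
| midnight | 0.75 M | 1 M | 0.80 M | run made earlier |  |
| winter | 1 M | 1 M | 1.2 M | run made earlier |  |
| flask | 1.0 M | 1.00 M | 0.800 M |  | 4.0 d |

| run | time / d | electrophile / % | product / % |
|---|---|---|---|
| dawn | 0.250 | 80 | 19 |
| dawn | 0.833 | 41 | 58 |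
| dawn | 1.25 | 22 | 78 |
| dawn | 2.08 | 2 | 97 |
| dawn | 3.00 | 0 | 98 |
| dawn | 4.00 | 0 | 100 |
| dawn | 5.00 | 0 | 104 |
| midnight | 0.250 | 85 | 15 |
| midnight | 0.833 | 50 | 51 |
| midnight | 1.25 | 30 | 72 |
| midnight | 2.08 | 8 | 92 |
| midnight | 3.00 | 2 | 97 |
| midnight | 4.00 | 2 | 102 |
| midnight | 5.00 | 0 | 101 |
| winter | 0.417 | 78 | 25 |
| winter | 0.833 | 53 | 47 |
| winter | 1.25 | 37 | 64 |
| winter | 2.50 | 8 | 96 |
| winter | 5.00 | 0 | 101 |

(scatter of a reading: 1.5 percentage points)

* part of the electrophile that has reacted at 4.0 d
* share of the unused nucleophile that is free and not bound as protonated nucleophile, at 4.0 d

- the numbers in the tables scatter with a standard deviation of 1.5 percentage points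
- at the start none of the gas is in solution
- the earlier runs do not show how much of nucleophile is bound; that part of a forecast is a guess

Does the electrophile finish in time? The readings of the winter run, with the same electrophile charge, show product forming at about 0.564 M/d up to 0.833 d. At that pace the charge of the flask takes 1.77 d, less than the 4.0 d allowed, so the reckoning here expects product close to the 96% read in the winter run at 2.50 d, although the winter run held more scavenger, 1.2 M against 0.800 M.

Where, then, does the acid go? The runs do not show how much nucleophile is bound, but free nucleophile should stop near the saturation level of the gas. The number to carry is therefore the acid load, the electrophile charged divided by the saturation level of the gas, which for the flask is 5.00: acid to be placed per free nucleophile. The guess here is that the scavenger catches little and that half of the acid lands on the nucleophile. That gives 0.500 M of protonated nucleophile against 200 mM free, a free share of 28.6%.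

The forecast differs from this reckoning on the free share, giving 95% reacted and 70% free, with the caution "The free share is a guess". The flask gives 99.7% reacted and 25.8% free.

    nucleophile + acid set free ⇌ protonated nucleophile, settled at all times (K = 4900 /M)
    acid set free + free base ⇌ salt of the base, settled at all times (K = 1200 /M)
    acid set free + scavenger → scavenged by-product (k = 0.510 /M/h)
    electrophile + acid set free ⇌ idle adduct, settled at all times (K = 0.610 /M)
    gas ⇌ nucleophile, rate k5*(csat - [nucleophile]) (kL = 0.270 /h)
    electrophile + nucleophile → acid set free + product (k = 0.450 /M/h)

In the flask at 4.0 d, with a load of 5.00, the acid stands as 0.564 M of protonated nucleophile and 0.413 M of salt of the base, with 0.0195 M of scavenged by-product and 5.86 × 10⁻⁴ M of acid set free. The protonated form, the resting state of the unused nucleophile, exceeds the 0.197 M of free nucleophile. The neighbour charged with 0.25 M of electrophile has a load of 1.25, and the same even split gives 61.5%. That neighbour gives 62.7%, with 0.119 M of protonated nucleophile beside 0.200 M free.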